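(The rate constants are made up; the rest is arithmetic.)

The amounts came first. The recipes put 1.60 mM of D against 2.0 mM of J, less D than J, so D was the limiting reagent, and L, made one for one from D, had a ceiling of 80.0% of the J charged.

| flask | J | D | temperature | time |
|---|---|---|---|---|
| maple | 2.0 mM | 0.800 equiv | 40 °C | 5.0 s |
| ash | 2.0 mM | 0.800 equiv | 15 °C | 5.0 s |
| larch | 2.0 mM | 0.800 equiv | 65 °C | 5.0 s |
| birch | 2.0 mM | 0.800 equiv | −10 °C | 5.0 s |

    J + D ⇌ J.D (K1 = 26000 L mol⁻¹, k1 = 5400 L mol⁻¹ s⁻¹, Ea1 = 25.0 kJ mol⁻¹, ΔH1 = 20.0 kJ mol⁻¹)
    J ⇌ X (K2 = 0.16, k2 = 0.19 s⁻¹, Ea2 = 88.0 kJ mol⁻¹, ΔH2 = −67.0 kJ mol⁻¹)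
    J → G (k3 = 0.24 s⁻¹, Ea3 = 75.0 kJ mol⁻¹)
    J.D → L (k4 = 1.1 s⁻¹, Ea4 = 66.0 kJ mol⁻¹)
    D + G ⇌ D.G (K5 = 800 L mol⁻¹, k5 = 330 L mol⁻¹ s⁻¹, Ea5 = 47.0 kJ mol⁻¹, ΔH5 = −25.0 kJ mol⁻¹)
    D.G → Z (k6 = 0.26 s⁻¹, Ea6 = 84.0 kJ mol⁻¹)
    (constants at 40 °C)

1. which flask leads in amount of L, in percent of the J charged ("all alike" within 1.5 percentage points) (maple / ash / larch / birch / all alike)
2. how much L is there at the end, in percent of the J charged: maple
3. how much L is there at the end, in percent of the J charged: ash
4. how much L is there at the end, in percent of the J charged: larch
5. how much L is there at the end, in percent of the J charged: birch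

- the list of constants is for 40 °C, to be carried to other temperatures by the activation energies and enthalpies

I asked first where D went. I set J ⇌ X aside, took the binding as one-way, and gave J two exits: binding to D at a rate proportional to [J][D], and leaking to G at a rate proportional to [J]. I divided the leak by the binding, and [J] and time dropped out. G gained per D spent was the leak constant over the binding constant times [D]. So in this reckoning [D] fell exponentially with the G made, and the surplus of J, 0.400 mM, left by the leak.

That gave me one number. The surplus number is the surplus of J times the binding constant over the leak constant, and it counts how many times the leak must shrink [D] by a factor of e while the surplus leaves. In this reckoning the share of D that J failed to catch is roughly the exponential of minus this number.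

For maple I got 9.00, a share of 0.0123%. For larch, carrying both constants by their activation energies, I got 2.18, a share of 11.3%, so L in larch came to about 70.9%.

For ash I got 47.6, more than for maple, which taken by itself put the cold flasks first. One number was not enough: J.D still had to become L. So I added a clock number, the constant of J.D → L times the time: 5.50 for maple, 35.8 for larch, 0.610 for ash and 0.0445 for birch.

That put maple at 79.7%, ash below 36.5% and birch below 3.48%. My leader was maple.

The forecast named maple, with 78% for maple, 31% for ash, 73% for larch and 2.5% for birch, starting from “D is limiting, capping L at 80%”.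

The simulation gave maple the lead: maple 77.7%, ash 31.3%, larch 73.5%, birch 2.46%. Larch stood 6.5 percentage points under the ceiling, and its Z stood at 4.79% after 5.00 s. The surplus number had put the loss in larch at 9.0 points.

In the flask like maple with 0.200 equiv of D, the surplus number was 36.0, more than in maple, so I expected L near 19.9%. That flask gave 19.8% of L, with 51.9% as G.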